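**Strategy.** Succedaneaflavanone is a twofold-symmetric dimer. Its symmetry axis runs through the C6–C6'' biaryl bond, and each C6 lies on ring A between O5 and O7. The synthesis rests on cutting that bond into two identical halves. One iodochromone, iodinated at C6 by ortho direction from the chelated 5-hydroxyl, is homodimerized in a one-pot palladium-catalysed borylation/Suzuki–Miyaura sequence. This single operation creates the tetra-ortho-oxygenated biaryl and the complete bis(benzopyranone) core. The precursor is achiral and lacks ring B. Both C2 stereocentres are installed afterwards by a twofold, catalyst-controlled rhodium 1,4-addition of an arylboronic acid, and neutral hydrogenolysis of six benzyl ethers then gives the target.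

Key step: step 4

Remark: the structure defines only C2 and C2'' (both S) and gives no descriptor for the C6–C6'' axis, so the route sets the two stereocentres and leaves the axis uncontrolled; should rotation about it prove slow, both rotamers correspond to the structure as drawn. Double primes mark the second flavanone unit; single primes are used for the bichromone.

Step 1
Reactants: 1 5,7-dihydroxychromone; 2 benzyl bromide
Product: 3 7-(benzyloxy)-5-hydroxychromone
Conditions: BnBr (1.05 equiv), K2CO3 (1.2 equiv), acetone, reflux
Reagents that add atoms: benzyl bromide, BrCc1ccccc1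
Why: Williamson ether synthesis, selective because the 7-hydroxyl is the more acidic, unchelated phenol while the 5-hydroxyl is held in a hydrogen bond to the C4 carbonyl and should stay free.

Step 2
Reactants: 3 7-(benzyloxy)-5-hydroxychromone; 4 benzyltrimethylammonium dichloroiodate
Product: 5 7-(benzyloxy)-5-hydroxy-6-iodochromone
Conditions: BnMe3N ICl2 (1.05 equiv), CaCO3, CH2Cl2/MeOH, rt
Reagents that add atoms: benzyltrimethylammonium dichloroiodate, C[N+](C)(C)Cc1ccccc1.Cl[I-]Cl
Why: Electrophilic aromatic iodination directed ortho to the only free, chelated phenol, which should place iodine at C6 between O5 and O7 as is known for 5-hydroxy-7-alkoxyflavones with this reagent.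

Step 3
Reactants: 5 7-(benzyloxy)-5-hydroxy-6-iodochromone; 2 benzyl bromide
Product: 6 5,7-bis(benzyloxy)-6-iodochromone
Conditions: BnBr (1.5 equiv), K2CO3 (2.5 equiv), DMF, 60 °C
Reagents that add atoms: benzyl bromide, BrCc1ccccc1
Why: Williamson etherification of the chelated 5-hydroxyl under more forcing conditions, which removes the acidic proton before the coupling and puts the same protecting group on every oxygen.

Step 4
Reactants: 6 5,7-bis(benzyloxy)-6-iodochromone (two molecules); 7 bis(pinacolato)diboron
Product: 9 5,5',7,7'-tetrakis(benzyloxy)-6,6'-bichromone, via pinacol boronate 8 (not isolated)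
Conditions: Pd(OAc)2 (5 mol %), SPhos (10 mol %), B2pin2 (0.55 equiv), K3PO4 (3 equiv), 1,4-dioxane/H2O (10:1), 90 °C
Reagents that add atoms: none
Why: Zerovalent palladium ligated by SPhos inserts into the C6–I bond of 6; about half of the arylpalladium iodide is borylated by B2pin2 to boronate 8, which transmetalates onto the remaining arylpalladium iodide, and reductive elimination forms the C6–C6' bond. The closest known reaction type is the one-pot Miyaura borylation/Suzuki–Miyaura homodimerization of ortho-oxygenated aryl halides of the chromanone and xanthone families, with dialkylbiarylphosphines as the established ligands for tetra-ortho-substituted biaryls. No ring is closed and no stereocentre is created; the new axis is left uncontrolled. The step needs site selectivity for C6 over C8, which the iodine placed between O5 and O7 fixes, and it needs no cross-selectivity because both partners arise from the same iodide, which is the twofold symmetry of the target put to use. It also needs the coupling to outrun protodeboronation of 8, hydrodeiodination of 6 and hydroxide attack at C2 of the chromone, which the bulky electron-rich ligand, the mild phosphate base and the small water content are meant to secure.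

Step 5
Reactants: 9 5,5',7,7'-tetrakis(benzyloxy)-6,6'-bichromone; 10 4-(benzyloxy)phenylboronic acid
Product: 11 (2S,2''S)-hexa-O-benzylsuccedaneaflavanone
Conditions: [Rh(OH)(cod)]2 (3 mol %), (S)-MeO-F12-BIPHEP (6.6 mol %), 10 (5 equiv), CH2Cl2/H2O (20:1), 35 °C
Reagents that add atoms: 4-(benzyloxy)phenylboronic acid, OB(O)c1ccc(OCc2ccccc2)cc1
Why: Hayashi–Miyaura asymmetric 1,4-addition as known for 5,7-dioxygenated chromones, in which the arylrhodium species adds across C2=C3 of each chromone and water protonates the oxa-π-allylrhodium, each C2 centre being set by the chiral bisphosphine (catalyst control; the (S)-ligand is expected to give 2S by the quadrant model that gives (S)-3-arylcyclohexanones with (S)-biaryl bisphosphines, and the antipode is taken should the first run show the opposite sense), while the two independent additions should channel the minor sense into a separable (2R,2''S) diastereomer.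

Step 6
Reactants: 11 (2S,2''S)-hexa-O-benzylsuccedaneaflavanone
Product: 12 succedaneaflavanone
Conditions: H2 (1 atm), Pd/C (10 wt %), EtOAc/MeOH (1:1), rt, stopped after uptake of six equivalents
Reagents that add atoms: none
Why: Catalytic hydrogenolysis of six aryl benzyl ethers under neutral conditions, which offers no base-induced ring opening to the chalcone and so should leave both C2 centres untouched.

**Compound list**

1 | 5,7-dihydroxy-4H-chromen-4-one (5,7-dihydroxychromone) | O=c1ccoc2cc(O)cc(O)c12 | starting material
2 | benzyl bromide | BrCc1ccccc1 | starting material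
3 | 7-(benzyloxy)-5-hydroxy-4H-chromen-4-one | O=c1ccoc2cc(OCc3ccccc3)cc(O)c12 | intermediate
4 | benzyltrimethylammonium dichloroiodate | C[N+](C)(C)Cc1ccccc1.Cl[I-]Cl | starting material
5 | 7-(benzyloxy)-5-hydroxy-6-iodo-4H-chromen-4-one | O=c1ccoc2cc(OCc3ccccc3)c(I)c(O)c12 | intermediate
6 | 5,7-bis(benzyloxy)-6-iodo-4H-chromen-4-one | O=c1ccoc2cc(OCc3ccccc3)c(I)c(OCc3ccccc3)c12 | intermediate
7 | bis(pinacolato)diboron | CC1(C)OB(OC1(C)C)B1OC(C)(C)C(C)(C)O1 | starting material
8 | 5,7-bis(benzyloxy)-6-(4,4,5,5-tetramethyl-1,3,2-dioxaborolan-2-yl)-4H-chromen-4-one | O=c1ccoc2cc(OCc3ccccc3)c(B3OC(C)(C)C(C)(C)O3)c(OCc3ccccc3)c12 | intermediate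
9 | 5,5',7,7'-tetrakis(benzyloxy)-4H,4'H-[6,6'-bichromene]-4,4'-dione | O=c1ccoc2cc(OCc3ccccc3)c(-c3c(OCc4ccccc4)cc4occc(=O)c4c3OCc3ccccc3)c(OCc3ccccc3)c12 | intermediate
10 | 4-(benzyloxy)phenylboronic acid | OB(O)c1ccc(OCc2ccccc2)cc1 | starting material
11 | (2S,2'S)-5,5',7,7'-tetrakis(benzyloxy)-2,2'-bis[4-(benzyloxy)phenyl]-2,2',3,3'-tetrahydro-4H,4'H-[6,6'-bichromene]-4,4'-dione (hexa-O-benzylsuccedaneaflavanone) | O=C1C[C@@H](c2ccc(OCc3ccccc3)cc2)Oc2cc(OCc3ccccc3)c(-c3c(OCc4ccccc4)cc4c(c3OCc3ccccc3)C(=O)C[C@@H](c3ccc(OCc5ccccc5)cc3)O4)c(OCc3ccccc3)c21 | intermediate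
12 | succedaneaflavanone, (2S,2'S)-5,5',7,7'-tetrahydroxy-2,2'-bis(4-hydroxyphenyl)-2,2',3,3'-tetrahydro-4H,4'H-[6,6'-bichromene]-4,4'-dione | O=C1C[C@@H](c2ccc(O)cc2)Oc2cc(O)c(-c3c(O)cc4c(c3O)C(=O)C[C@@H](c3ccc(O)cc3)O4)c(O)c21 | target

**Step count and risks**

Total step count: 6. Longest linear sequence: 6 steps, from 1 to 12.

Steps most likely to fail:

1. Step 4. Transmetalation at the palladium centre flanked by two ortho benzyloxy groups may be slow. Protodeboronation of the boronate, hydrodeiodination, palladation of a neighbouring benzyl ring (intramolecular C–H arylation) or hydroxide-induced opening of the chromone could then outrun biaryl formation. The fallback sets out from 6 and separates metalation from coupling under base-free conditions. Pd(PPh3)4 and hexamethylditin in toluene at 100 °C should give 5,7-bis(benzyloxy)-6-(trimethylstannyl)chromone F1. Copper monochloride (CuCl) in N,N-dimethylacetamide under air at rt should then effect oxidative homocoupling through an arylcopper species. The fallback comes back to the route at 9.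

2. Step 5. The second 1,4-addition may stall on the hindered bichromone, or the catalyst may read the two chromone units unequally, leaving mono-adduct and the (2R,2''S) diastereomer. Protodeboronation of the boronic acid may also consume the aryl donor. The fallback sets out from 6 and sets the stereocentre on the monomer before the biaryl bond is made. Asymmetric conjugate addition of 10 with Pd(OCOCF3)2, the t-BuPyOX antipode that gives 2S, NH4PF6 and water in 1,2-dichloroethane at 60 °C stays at divalent palladium throughout and should leave the C–I bond alone. It should give (S)-5,7-bis(benzyloxy)-2-[4-(benzyloxy)phenyl]-6-iodochroman-4-one F2. Pd(PPh3)4 and hexamethylditin in toluene at 100 °C should then give (S)-5,7-bis(benzyloxy)-2-[4-(benzyloxy)phenyl]-6-(trimethylstannyl)chroman-4-one F3. CuCl in N,N-dimethylacetamide under air at rt should dimerize F3 without base, so C2 should not epimerize. The fallback comes back to the route at 11.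

3. Step 6. Over-reduction may cleave the benzylic C2–O1 bonds to dihydrochalcones or reduce the ketones, and the hindered 5-O-benzyl ethers may be cleaved incompletely. The fallback sets out from 11 and replaces reduction by Lewis-acid dealkylation. BCl3 with pentamethylbenzene as cation scavenger in CH2Cl2 at −78 °C should cleave all six ethers, with chelation to the C4 carbonyl assisting cleavage of the 5-O-benzyl groups. It arrives directly at 12 and makes no new compound.

Further compounds
F1 | step 4 | 5,7-bis(benzyloxy)-6-(trimethylstannyl)-4H-chromen-4-one | O=c1ccoc2cc(OCc3ccccc3)c([Sn](C)(C)C)c(OCc3ccccc3)c12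
F2 | step 5 | (S)-5,7-bis(benzyloxy)-2-[4-(benzyloxy)phenyl]-6-iodochroman-4-one | O=C1C[C@@H](c2ccc(OCc3ccccc3)cc2)Oc2cc(OCc3ccccc3)c(I)c(OCc3ccccc3)c21
F3 | step 5 | (S)-5,7-bis(benzyloxy)-2-[4-(benzyloxy)phenyl]-6-(trimethylstannyl)chroman-4-one | O=C1C[C@@H](c2ccc(OCc3ccccc3)cc2)Oc2cc(OCc3ccccc3)c([Sn](C)(C)C)c(OCc3ccccc3)c21
F0 | step 6 | none | none
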